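Assumption: the SMILES is read as the trans isomer (13R,17S)-17-(2-oxoheptyl)-1,5,10-triazabicyclo[11.4.0]heptadec-15-en-11-one; (R)-tert-butanesulfinamide, lithium acetylide–ethylenediamine complex and N-(3-bromopropyl)phthalimide are taken as cheap commercial materials.

## Retrosynthetic overview

1. Target ⇐ acid hydrolysis of a dioxolane after denosylation; the 13-membered lactam ring is closed last by intramolecular Mitsunobu N-alkylation of a nosylamide at the central spermidine nitrogen.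
2. The amide (4-aminobutan-1-ol) and the N-propyl arm (N-(3-bromopropyl)phthalimide) are attached intermolecularly to a trans-2,6-disubstituted tetrahydropyridine (ring A, formed first).
3. Ring A ⇐ intramolecular Mitsunobu N–C13 closure (inversion) of a (Z)-allylic nosylamide onto a homoallylic (S)-alcohol, so the trans relationship comes from two independently set centres.
4. C17 and the 2-oxoheptyl chain ⇐ intermolecular Mannich addition of the heptan-2-one enolate to an (R)-N-tert-butanesulfinyl ynimine (key C–C bond); Z-alkene by Lindlar reduction.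
5. Ynimine ⇐ ynal ⇐ (R)-epoxide (hydrolytic kinetic resolution) + acetylide + DMF, from but-3-en-1-ol.

## Route

Step 1
Reactants: 1 but-3-en-1-ol
Product: 2 1-[(but-3-en-1-yloxy)methyl]-4-methoxybenzene
Conditions: NaH, 4-methoxybenzyl chloride, n-Bu4NI (cat.), THF/DMF, 0 °C to rt
Reagents that add atoms: 4-methoxybenzyl chloride, COc1ccc(CCl)cc1
Why: Williamson ether synthesis of a primary alkoxide with a benzylic chloride gives the PMB ether, which is later removable oxidatively.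

Step 2
Reactants: 2 1-[(but-3-en-1-yloxy)methyl]-4-methoxybenzene
Product: 3 rac-2-{2-[(4-methoxybenzyl)oxy]ethyl}oxirane
Conditions: mCPBA, NaHCO3, CH2Cl2, 0 °C to rt
Reagents that add atoms: 3-chloroperoxybenzoic acid (mCPBA), OOC(=O)c1cccc(Cl)c1
Why: Prilezhaev epoxidation of the terminal alkene is clean and leaves the PMB ether untouched.

Step 3
Reactants: 3 rac-2-{2-[(4-methoxybenzyl)oxy]ethyl}oxirane
Product: 4 (R)-2-{2-[(4-methoxybenzyl)oxy]ethyl}oxirane
Conditions: (R,R)-N,N'-bis(3,5-di-tert-butylsalicylidene)-1,2-cyclohexanediaminocobalt acetate [(R,R)-(salen)Co(OAc), trivalent cobalt] 0.5 mol %, H2O 0.55 equiv, THF, 0 °C to rt; chromatography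
Reagents that add atoms: none
Why: Jacobsen hydrolytic kinetic resolution, in which this catalyst enantiomer hydrolyses the (S)-epoxide and leaves (R)-4 in high ee (maximum 50 %); this fixes the carbon that becomes C13.

Step 4
Reactants: 4 (R)-2-{2-[(4-methoxybenzyl)oxy]ethyl}oxirane; 5 lithium acetylide–ethylenediamine complex
Product: 6 (S)-1-[(4-methoxybenzyl)oxy]hex-5-yn-3-ol
Conditions: LiC≡CH·H2NCH2CH2NH2, DMSO, 15 °C to rt; H2O
Reagents that add atoms: none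
Why: SN2 opening of the terminal epoxide at CH2 by acetylide does not touch the stereocentre, so the (R)-epoxide gives the (S)-homopropargylic alcohol.

Step 5
Reactants: 6 (S)-1-[(4-methoxybenzyl)oxy]hex-5-yn-3-ol
Product: 7 (S)-tert-butyl({1-[(4-methoxybenzyl)oxy]hex-5-yn-3-yl}oxy)diphenylsilane
Conditions: TBDPSCl, imidazole, DMF, rt
Reagents that add atoms: tert-butyl(chloro)diphenylsilane, CC(C)(C)[Si](Cl)(c1ccccc1)c1ccccc1
Why: Silylation gives an ether that survives n-BuLi, the titanium enolate and the later HCl/MeOH treatment.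

Step 6
Reactants: 7 (S)-tert-butyl({1-[(4-methoxybenzyl)oxy]hex-5-yn-3-yl}oxy)diphenylsilane; 8 N,N-dimethylformamide
Product: 10 (S)-5-[(tert-butyldiphenylsilyl)oxy]-7-[(4-methoxybenzyl)oxy]hept-2-ynal, via lithium alkynide 9 (not isolated)
Conditions: n-BuLi, THF, −78 °C; DMF, −78 to 0 °C; poured into cold aq. KH2PO4
Reagents that add atoms: none
Why: Deprotonation of the terminal alkyne and formylation with DMF (Bouveault-type) gives the ynal after inverse acidic quench.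

Step 7
Reactants: 10 (S)-5-[(tert-butyldiphenylsilyl)oxy]-7-[(4-methoxybenzyl)oxy]hept-2-ynal; 11 (R)-2-methylpropane-2-sulfinamide
Product: 12 (R,E)-N-{(S)-5-[(tert-butyldiphenylsilyl)oxy]-7-[(4-methoxybenzyl)oxy]hept-2-yn-1-ylidene}-2-methylpropane-2-sulfinamide
Conditions: CuSO4 (anhydrous), CH2Cl2, rt
Reagents that add atoms: none
Why: Ellman condensation of a non-enolisable aldehyde with the sulfinamide gives the (E)-sulfinyl imine under mild dehydrating conditions.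

Step 8
Reactants: 12 (R,E)-N-{(S)-5-[(tert-butyldiphenylsilyl)oxy]-7-[(4-methoxybenzyl)oxy]hept-2-yn-1-ylidene}-2-methylpropane-2-sulfinamide; 13 heptan-2-one
Product: 16 (R)-N-{(3S,7S)-3-[(tert-butyldiphenylsilyl)oxy]-1-[(4-methoxybenzyl)oxy]-9-oxotetradec-5-yn-7-yl}-2-methylpropane-2-sulfinamide, via lithium enolate of heptan-2-one 14 (not isolated), via triisopropoxytitanium enolate of heptan-2-one 15 (not isolated)
Conditions: LiN(iPr)2, THF, −78 °C; ClTi(OiPr)3, −78 °C; then 12, −78 °C; aq. NH4Cl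
Reagents that add atoms: none
Why: Intermolecular Mannich addition of the kinetic (methyl-side) titanium enolate to the non-enolisable sulfinyl imine proceeds 1,2 through a chelated chair transition state in which the (R)-sulfinyl group directs attack to the face giving the (S)-amine (future C17); the minor diastereomer is removed by chromatography.

Step 9
Reactants: 16 (R)-N-{(3S,7S)-3-[(tert-butyldiphenylsilyl)oxy]-1-[(4-methoxybenzyl)oxy]-9-oxotetradec-5-yn-7-yl}-2-methylpropane-2-sulfinamide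
Product: 17 (R)-N-{(3S,5Z,7S)-3-[(tert-butyldiphenylsilyl)oxy]-1-[(4-methoxybenzyl)oxy]-9-oxotetradec-5-en-7-yl}-2-methylpropane-2-sulfinamide
Conditions: H2 (1 atm), Pd/CaCO3 poisoned with Pb(OAc)2 (Lindlar catalyst), quinoline, EtOAc, rt
Reagents that add atoms: none
Why: Lindlar semi-hydrogenation adds hydrogen syn to give the Z-alkene needed in ring A, and is done before any nitroarene is present.

Step 10
Reactants: 17 (R)-N-{(3S,5Z,7S)-3-[(tert-butyldiphenylsilyl)oxy]-1-[(4-methoxybenzyl)oxy]-9-oxotetradec-5-en-7-yl}-2-methylpropane-2-sulfinamide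
Product: 19 N-{(3S,5Z,7S)-3-[(tert-butyldiphenylsilyl)oxy]-1-[(4-methoxybenzyl)oxy]-9-oxotetradec-5-en-7-yl}-2-nitrobenzenesulfonamide, via amine hydrochloride 18 (not isolated)
Conditions: HCl (4 M in dioxane), MeOH, 0 °C; evaporate; 2-nitrobenzenesulfonyl chloride, sat. aq. NaHCO3/CH2Cl2, 0 °C to rt
Reagents that add atoms: 2-nitrobenzenesulfonyl chloride, O=[N+]([O-])c1ccccc1S(=O)(=O)Cl
Why: Acidic methanolysis of the N-sulfinyl group followed by Schotten–Baumann sulfonylation traps the β-amino ketone at once as a non-basic, Mitsunobu-competent nosylamide without touching the stereocentre.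

Step 11
Reactants: 19 N-{(3S,5Z,7S)-3-[(tert-butyldiphenylsilyl)oxy]-1-[(4-methoxybenzyl)oxy]-9-oxotetradec-5-en-7-yl}-2-nitrobenzenesulfonamide
Product: 20 N-{(2S,3Z,6S)-6-[(tert-butyldiphenylsilyl)oxy]-8-[(4-methoxybenzyl)oxy]-1-(2-pentyl-1,3-dioxolan-2-yl)oct-3-en-2-yl}-2-nitrobenzenesulfonamide
Conditions: Me3SiOCH2CH2OSiMe3, Me3SiOSO2CF3 (cat.), CH2Cl2, −78 to −20 °C; pyridine quench
Reagents that add atoms: 1,2-bis(trimethylsilyloxy)ethane, C[Si](C)(C)OCCO[Si](C)(C)C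
Why: Noyori ketalisation masks the ketone under aprotic, cold conditions, which shuts down retro-Michael epimerisation of the β-amino ketone in all later basic steps.

Step 12
Reactants: 20 N-{(2S,3Z,6S)-6-[(tert-butyldiphenylsilyl)oxy]-8-[(4-methoxybenzyl)oxy]-1-(2-pentyl-1,3-dioxolan-2-yl)oct-3-en-2-yl}-2-nitrobenzenesulfonamide
Product: 21 N-{(2S,3Z,6S)-6-hydroxy-8-[(4-methoxybenzyl)oxy]-1-(2-pentyl-1,3-dioxolan-2-yl)oct-3-en-2-yl}-2-nitrobenzenesulfonamide
Conditions: n-Bu4NF, THF, rt to 40 °C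
Reagents that add atoms: none
Why: Fluoride desilylation frees the secondary alcohol while the ketal, PMB ether and sulfonamide are inert.

Step 13
Reactants: 21 N-{(2S,3Z,6S)-6-hydroxy-8-[(4-methoxybenzyl)oxy]-1-(2-pentyl-1,3-dioxolan-2-yl)oct-3-en-2-yl}-2-nitrobenzenesulfonamide
Product: 22 (2R,6S)-2-{2-[(4-methoxybenzyl)oxy]ethyl}-1-[(2-nitrophenyl)sulfonyl]-6-[(2-pentyl-1,3-dioxolan-2-yl)methyl]-1,2,3,6-tetrahydropyridine
Conditions: PPh3, diisopropyl azodicarboxylate (DIAD), THF (0.02 M), 0 °C to rt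
Reagents that add atoms: none
Why: Intramolecular Fukuyama–Mitsunobu N-alkylation (6-exo, favoured by the Z-alkene) displaces the activated (S)-carbinol with clean SN2 inversion, giving the (R)-centre and hence the trans-2,6-disubstituted ring A.

Step 14
Reactants: 22 (2R,6S)-2-{2-[(4-methoxybenzyl)oxy]ethyl}-1-[(2-nitrophenyl)sulfonyl]-6-[(2-pentyl-1,3-dioxolan-2-yl)methyl]-1,2,3,6-tetrahydropyridine
Product: 23 2-{(2R,6S)-1-[(2-nitrophenyl)sulfonyl]-6-[(2-pentyl-1,3-dioxolan-2-yl)methyl]-1,2,3,6-tetrahydropyridin-2-yl}ethan-1-ol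
Conditions: 2,3-dichloro-5,6-dicyano-1,4-benzoquinone (DDQ), CH2Cl2/pH 7 buffer, 0 °C to rt
Reagents that add atoms: none
Why: Oxidative PMB cleavage by DDQ is selective for the electron-rich benzyl ether and tolerates the ketal, the alkene and the sulfonamide.

Step 15
Reactants: 23 2-{(2R,6S)-1-[(2-nitrophenyl)sulfonyl]-6-[(2-pentyl-1,3-dioxolan-2-yl)methyl]-1,2,3,6-tetrahydropyridin-2-yl}ethan-1-ol
Product: 24 2-{(2R,6S)-1-[(2-nitrophenyl)sulfonyl]-6-[(2-pentyl-1,3-dioxolan-2-yl)methyl]-1,2,3,6-tetrahydropyridin-2-yl}acetic acid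
Conditions: 2,2,6,6-tetramethylpiperidin-1-oxyl (TEMPO, cat.), PhI(OAc)2, MeCN/H2O, rt
Reagents that add atoms: water, O
Why: Oxoammonium (TEMPO/PhI(OAc)2) oxidation takes the primary alcohol through the aldehyde hydrate to the acid while the nitrogen is still a non-oxidisable sulfonamide.

Step 16
Reactants: 24 2-{(2R,6S)-1-[(2-nitrophenyl)sulfonyl]-6-[(2-pentyl-1,3-dioxolan-2-yl)methyl]-1,2,3,6-tetrahydropyridin-2-yl}acetic acid; 25 4-aminobutan-1-ol
Product: 26 N-(4-hydroxybutyl)-2-{(2R,6S)-1-[(2-nitrophenyl)sulfonyl]-6-[(2-pentyl-1,3-dioxolan-2-yl)methyl]-1,2,3,6-tetrahydropyridin-2-yl}acetamide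
Conditions: N-(3-dimethylaminopropyl)-N'-ethylcarbodiimide hydrochloride (EDC·HCl), 1-hydroxybenzotriazole, iPr2NEt, CH2Cl2, 0 °C to rt
Reagents that add atoms: none
Why: Carbodiimide amide coupling is chemoselective for the amine of the amino alcohol over its hydroxyl.

Step 17
Reactants: 26 N-(4-hydroxybutyl)-2-{(2R,6S)-1-[(2-nitrophenyl)sulfonyl]-6-[(2-pentyl-1,3-dioxolan-2-yl)methyl]-1,2,3,6-tetrahydropyridin-2-yl}acetamide
Product: 27 N-(4-hydroxybutyl)-2-{(2R,6S)-6-[(2-pentyl-1,3-dioxolan-2-yl)methyl]-1,2,3,6-tetrahydropyridin-2-yl}acetamide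
Conditions: PhSH, K2CO3, MeCN, rt
Reagents that add atoms: none
Why: Fukuyama denosylation (thiolate SNAr through a Meisenheimer adduct, loss of SO2) frees the ring amine without touching either stereocentre.

Step 18
Reactants: 27 N-(4-hydroxybutyl)-2-{(2R,6S)-6-[(2-pentyl-1,3-dioxolan-2-yl)methyl]-1,2,3,6-tetrahydropyridin-2-yl}acetamide; 28 N-(3-bromopropyl)phthalimide
Product: 29 2-{(2R,6S)-1-[3-(1,3-dioxoisoindolin-2-yl)propyl]-6-[(2-pentyl-1,3-dioxolan-2-yl)methyl]-1,2,3,6-tetrahydropyridin-2-yl}-N-(4-hydroxybutyl)acetamide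
Conditions: K2CO3, MeCN, 80 °C (sealed), 24–48 h
Reagents that add atoms: none
Why: SN2 N-alkylation of the hindered secondary amine with a primary bromide installs the three-carbon arm, and the amide NH and alcohol do not compete under carbonate.

Step 19
Reactants: 29 2-{(2R,6S)-1-[3-(1,3-dioxoisoindolin-2-yl)propyl]-6-[(2-pentyl-1,3-dioxolan-2-yl)methyl]-1,2,3,6-tetrahydropyridin-2-yl}-N-(4-hydroxybutyl)acetamide
Product: 30 2-{(2R,6S)-1-(3-aminopropyl)-6-[(2-pentyl-1,3-dioxolan-2-yl)methyl]-1,2,3,6-tetrahydropyridin-2-yl}-N-(4-hydroxybutyl)acetamide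
Conditions: N2H4·H2O, EtOH, 60 °C, under N2
Reagents that add atoms: none
Why: Ing–Manske hydrazinolysis (Gabriel synthesis) releases the primary amine, and the secondary amide and ketal are stable to it.

Step 20
Reactants: 30 2-{(2R,6S)-1-(3-aminopropyl)-6-[(2-pentyl-1,3-dioxolan-2-yl)methyl]-1,2,3,6-tetrahydropyridin-2-yl}-N-(4-hydroxybutyl)acetamide
Product: 31 N-(4-hydroxybutyl)-2-{(2R,6S)-1-{3-[(2-nitrophenyl)sulfonamido]propyl}-6-[(2-pentyl-1,3-dioxolan-2-yl)methyl]-1,2,3,6-tetrahydropyridin-2-yl}acetamide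
Conditions: 2-nitrobenzenesulfonyl chloride (1.05 equiv), Et3N, CH2Cl2, −10 to 0 °C
Reagents that add atoms: 2-nitrobenzenesulfonyl chloride, O=[N+]([O-])c1ccccc1S(=O)(=O)Cl
Why: N-Sulfonylation is chemoselective for the primary amine over the primary alcohol and sets up the acidic N–H for ring closure.

Step 21
Reactants: 31 N-(4-hydroxybutyl)-2-{(2R,6S)-1-{3-[(2-nitrophenyl)sulfonamido]propyl}-6-[(2-pentyl-1,3-dioxolan-2-yl)methyl]-1,2,3,6-tetrahydropyridin-2-yl}acetamide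
Product: 32 (13R,17S)-5-[(2-nitrophenyl)sulfonyl]-17-[(2-pentyl-1,3-dioxolan-2-yl)methyl]-1,5,10-triazabicyclo[11.4.0]heptadec-15-en-11-one
Conditions: PPh3, DIAD, toluene/THF, slow addition of 31 to 2 mM, rt
Reagents that add atoms: none
Why: Macrocyclising Fukuyama–Mitsunobu alkylation of the nosylamide by the primary alcohol closes the 13-membered ring at an unhindered CH2 under high dilution, with only the nosylamide N–H acidic enough to react.

Step 22
Reactants: 32 (13R,17S)-5-[(2-nitrophenyl)sulfonyl]-17-[(2-pentyl-1,3-dioxolan-2-yl)methyl]-1,5,10-triazabicyclo[11.4.0]heptadec-15-en-11-one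
Product: 33 (13R,17S)-17-[(2-pentyl-1,3-dioxolan-2-yl)methyl]-1,5,10-triazabicyclo[11.4.0]heptadec-15-en-11-one
Conditions: PhSH, K2CO3, MeCN, rt
Reagents that add atoms: none
Why: Fukuyama denosylation is carried out while the ketone is still a ketal, so the basic thiolate cannot trigger retro-Michael epimerisation at C17.

Step 23
Reactants: 33 (13R,17S)-17-[(2-pentyl-1,3-dioxolan-2-yl)methyl]-1,5,10-triazabicyclo[11.4.0]heptadec-15-en-11-one
Product: 34 (13R,17S)-17-(2-oxoheptyl)-1,5,10-triazabicyclo[11.4.0]heptadec-15-en-11-one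
Conditions: 2 M aq. HCl/THF, 40 °C; cold aq. NaHCO3 to pH 8–9, CHCl3 extraction
Reagents that add atoms: water, O
Why: Acid-catalysed ketal hydrolysis unveils the ketone while both amines are protonated, which blocks retro-Michael opening and keeps the C17 configuration.

## Compound list

1 | but-3-en-1-ol | C=CCCO | starting material
2 | 1-[(but-3-en-1-yloxy)methyl]-4-methoxybenzene | COc1ccc(COCCC=C)cc1 | intermediate
3 | rac-2-{2-[(4-methoxybenzyl)oxy]ethyl}oxirane | COc1ccc(COCCC2CO2)cc1 | intermediate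
4 | (R)-2-{2-[(4-methoxybenzyl)oxy]ethyl}oxirane | COc1ccc(COCC[C@@H]2CO2)cc1 | intermediate
5 | lithium acetylide–ethylenediamine complex | [Li+].[C-]#C.NCCN | starting material
6 | (S)-1-[(4-methoxybenzyl)oxy]hex-5-yn-3-ol | COc1ccc(COCC[C@@H](O)CC#C)cc1 | intermediate
7 | (S)-tert-butyl({1-[(4-methoxybenzyl)oxy]hex-5-yn-3-yl}oxy)diphenylsilane | COc1ccc(COCC[C@@H](O[Si](c2ccccc2)(c2ccccc2)C(C)(C)C)CC#C)cc1 | intermediate
8 | N,N-dimethylformamide | CN(C)C=O | starting material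
9 | lithium alkynide of 7 | COc1ccc(COCC[C@@H](O[Si](c2ccccc2)(c2ccccc2)C(C)(C)C)CC#[C-])cc1.[Li+] | intermediate (not isolated)
10 | (S)-5-[(tert-butyldiphenylsilyl)oxy]-7-[(4-methoxybenzyl)oxy]hept-2-ynal | COc1ccc(COCC[C@@H](O[Si](c2ccccc2)(c2ccccc2)C(C)(C)C)CC#CC=O)cc1 | intermediate
11 | (R)-2-methylpropane-2-sulfinamide | CC(C)(C)[S@@](=O)N | starting material
12 | (R,E)-N-{(S)-5-[(tert-butyldiphenylsilyl)oxy]-7-[(4-methoxybenzyl)oxy]hept-2-yn-1-ylidene}-2-methylpropane-2-sulfinamide | CC(C)(C)[S@@](=O)/N=C/C#CC[C@H](O[Si](c1ccccc1)(c1ccccc1)C(C)(C)C)CCOCc1ccc(OC)cc1 | intermediate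
13 | heptan-2-one | CCCCCC(C)=O | starting material
14 | lithium enolate of heptan-2-one (lithium hept-1-en-2-olate) | [Li+].[O-]C(=C)CCCCC | intermediate (not isolated)
15 | triisopropoxytitanium enolate of heptan-2-one | C=C(CCCCC)O[Ti](OC(C)C)(OC(C)C)OC(C)C | intermediate (not isolated)
16 | (R)-N-{(3S,7S)-3-[(tert-butyldiphenylsilyl)oxy]-1-[(4-methoxybenzyl)oxy]-9-oxotetradec-5-yn-7-yl}-2-methylpropane-2-sulfinamide | CCCCCC(=O)C[C@H](N[S@](=O)C(C)(C)C)C#CC[C@H](O[Si](c1ccccc1)(c1ccccc1)C(C)(C)C)CCOCc1ccc(OC)cc1 | intermediate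
17 | (R)-N-{(3S,5Z,7S)-3-[(tert-butyldiphenylsilyl)oxy]-1-[(4-methoxybenzyl)oxy]-9-oxotetradec-5-en-7-yl}-2-methylpropane-2-sulfinamide | CCCCCC(=O)C[C@H](N[S@](=O)C(C)(C)C)/C=C\C[C@H](O[Si](c1ccccc1)(c1ccccc1)C(C)(C)C)CCOCc1ccc(OC)cc1 | intermediate
18 | (3S,5Z,7S)-7-amino-3-[(tert-butyldiphenylsilyl)oxy]-1-[(4-methoxybenzyl)oxy]tetradec-5-en-9-one hydrochloride | CCCCCC(=O)C[C@H](N)/C=C\C[C@H](O[Si](c1ccccc1)(c1ccccc1)C(C)(C)C)CCOCc1ccc(OC)cc1.Cl | intermediate (not isolated)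
19 | N-{(3S,5Z,7S)-3-[(tert-butyldiphenylsilyl)oxy]-1-[(4-methoxybenzyl)oxy]-9-oxotetradec-5-en-7-yl}-2-nitrobenzenesulfonamide | CCCCCC(=O)C[C@H](NS(=O)(=O)c1ccccc1[N+](=O)[O-])/C=C\C[C@H](O[Si](c1ccccc1)(c1ccccc1)C(C)(C)C)CCOCc1ccc(OC)cc1 | intermediate
20 | N-{(2S,3Z,6S)-6-[(tert-butyldiphenylsilyl)oxy]-8-[(4-methoxybenzyl)oxy]-1-(2-pentyl-1,3-dioxolan-2-yl)oct-3-en-2-yl}-2-nitrobenzenesulfonamide | CCCCCC1(C[C@H](NS(=O)(=O)c2ccccc2[N+](=O)[O-])/C=C\C[C@H](O[Si](c2ccccc2)(c2ccccc2)C(C)(C)C)CCOCc2ccc(OC)cc2)OCCO1 | intermediate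
21 | N-{(2S,3Z,6S)-6-hydroxy-8-[(4-methoxybenzyl)oxy]-1-(2-pentyl-1,3-dioxolan-2-yl)oct-3-en-2-yl}-2-nitrobenzenesulfonamide | CCCCCC1(C[C@H](NS(=O)(=O)c2ccccc2[N+](=O)[O-])/C=C\C[C@H](O)CCOCc2ccc(OC)cc2)OCCO1 | intermediate
22 | (2R,6S)-2-{2-[(4-methoxybenzyl)oxy]ethyl}-1-[(2-nitrophenyl)sulfonyl]-6-[(2-pentyl-1,3-dioxolan-2-yl)methyl]-1,2,3,6-tetrahydropyridine | CCCCCC1(C[C@H]2C=CC[C@H](CCOCc3ccc(OC)cc3)N2S(=O)(=O)c2ccccc2[N+](=O)[O-])OCCO1 | intermediate
23 | 2-{(2R,6S)-1-[(2-nitrophenyl)sulfonyl]-6-[(2-pentyl-1,3-dioxolan-2-yl)methyl]-1,2,3,6-tetrahydropyridin-2-yl}ethan-1-ol | CCCCCC1(C[C@H]2C=CC[C@H](CCO)N2S(=O)(=O)c2ccccc2[N+](=O)[O-])OCCO1 | intermediate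
24 | 2-{(2R,6S)-1-[(2-nitrophenyl)sulfonyl]-6-[(2-pentyl-1,3-dioxolan-2-yl)methyl]-1,2,3,6-tetrahydropyridin-2-yl}acetic acid | CCCCCC1(C[C@H]2C=CC[C@H](CC(=O)O)N2S(=O)(=O)c2ccccc2[N+](=O)[O-])OCCO1 | intermediate
25 | 4-aminobutan-1-ol | NCCCCO | starting material
26 | N-(4-hydroxybutyl)-2-{(2R,6S)-1-[(2-nitrophenyl)sulfonyl]-6-[(2-pentyl-1,3-dioxolan-2-yl)methyl]-1,2,3,6-tetrahydropyridin-2-yl}acetamide | CCCCCC1(C[C@H]2C=CC[C@H](CC(=O)NCCCCO)N2S(=O)(=O)c2ccccc2[N+](=O)[O-])OCCO1 | intermediate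
27 | N-(4-hydroxybutyl)-2-{(2R,6S)-6-[(2-pentyl-1,3-dioxolan-2-yl)methyl]-1,2,3,6-tetrahydropyridin-2-yl}acetamide | CCCCCC1(C[C@H]2C=CC[C@H](CC(=O)NCCCCO)N2)OCCO1 | intermediate
28 | N-(3-bromopropyl)phthalimide | O=C1N(CCCBr)C(=O)c2ccccc12 | starting material
29 | 2-{(2R,6S)-1-[3-(1,3-dioxoisoindolin-2-yl)propyl]-6-[(2-pentyl-1,3-dioxolan-2-yl)methyl]-1,2,3,6-tetrahydropyridin-2-yl}-N-(4-hydroxybutyl)acetamide | CCCCCC1(C[C@H]2C=CC[C@H](CC(=O)NCCCCO)N2CCCN2C(=O)c3ccccc3C2=O)OCCO1 | intermediate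
30 | 2-{(2R,6S)-1-(3-aminopropyl)-6-[(2-pentyl-1,3-dioxolan-2-yl)methyl]-1,2,3,6-tetrahydropyridin-2-yl}-N-(4-hydroxybutyl)acetamide | CCCCCC1(C[C@H]2C=CC[C@H](CC(=O)NCCCCO)N2CCCN)OCCO1 | intermediate
31 | N-(4-hydroxybutyl)-2-{(2R,6S)-1-{3-[(2-nitrophenyl)sulfonamido]propyl}-6-[(2-pentyl-1,3-dioxolan-2-yl)methyl]-1,2,3,6-tetrahydropyridin-2-yl}acetamide | CCCCCC1(C[C@H]2C=CC[C@H](CC(=O)NCCCCO)N2CCCNS(=O)(=O)c2ccccc2[N+](=O)[O-])OCCO1 | intermediate
32 | (13R,17S)-5-[(2-nitrophenyl)sulfonyl]-17-[(2-pentyl-1,3-dioxolan-2-yl)methyl]-1,5,10-triazabicyclo[11.4.0]heptadec-15-en-11-one | CCCCCC1(C[C@H]2C=CC[C@@H]3CC(=O)NCCCCN(S(=O)(=O)c4ccccc4[N+](=O)[O-])CCCN32)OCCO1 | intermediate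
33 | (13R,17S)-17-[(2-pentyl-1,3-dioxolan-2-yl)methyl]-1,5,10-triazabicyclo[11.4.0]heptadec-15-en-11-one | CCCCCC1(C[C@H]2C=CC[C@@H]3CC(=O)NCCCCNCCCN32)OCCO1 | intermediate
34 | (13R,17S)-17-(2-oxoheptyl)-1,5,10-triazabicyclo[11.4.0]heptadec-15-en-11-one | CCCCCC(=O)C[C@H]1C=CC[C@@H]2CC(=O)NCCCCNCCCN21 | target

## Step count and risks

Total step count: 23. Longest linear sequence: 23 steps (1 → 34).

Steps most likely to fail:

Step 8 (Mannich addition). The ketone titanium enolate may give modest diastereoselectivity or some conjugate addition to the ynimine. Fallback: set out from 12 and add the triisopropoxytitanium enolate of methyl acetate (LiN(iPr)2, then ClTi(OiPr)3, THF, −78 °C), the best-precedented Mannich partner for sulfinyl imines. This gives methyl (3S,7S)-3-{[(R)-tert-butylsulfinyl]amino}-7-[(tert-butyldiphenylsilyl)oxy]-9-[(4-methoxybenzyl)oxy]non-4-ynoate F1. Treatment with MeNH(OMe)·HCl and iPrMgCl (THF, −20 °C) converts it into (3S,7S)-3-{[(R)-tert-butylsulfinyl]amino}-7-[(tert-butyldiphenylsilyl)oxy]-N-methoxy-9-[(4-methoxybenzyl)oxy]-N-methylnon-4-ynamide F2. Addition of C5H11MgBr (THF, 0 °C) to this Weinreb amide comes back to the route at 16.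

Step 18 (N-alkylation of the hindered ring amine). The flanked secondary amine may alkylate slowly, and elimination of the bromide can compete. Fallback: set out from 27 and use conjugate addition to acrylonitrile (MeOH, 60 °C), which needs only a small, unhindered acceptor. This gives 2-{(2R,6S)-1-(2-cyanoethyl)-6-[(2-pentyl-1,3-dioxolan-2-yl)methyl]-1,2,3,6-tetrahydropyridin-2-yl}-N-(4-hydroxybutyl)acetamide F3. Reduction of the nitrile with NaBH4/CoCl2·6H2O (MeOH, 0 °C), which spares the amide, the ketal and the ring alkene, comes back to the route at 30 and bypasses 29.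

Step 21 (macrocyclisation). The Mitsunobu closure of a 13-membered ring may be slow against oligomerisation. Fallback: set out from 31 and convert the primary alcohol with I2, PPh3 and imidazole (CH2Cl2, 0 °C) into N-(4-iodobutyl)-2-{(2R,6S)-1-{3-[(2-nitrophenyl)sulfonamido]propyl}-6-[(2-pentyl-1,3-dioxolan-2-yl)methyl]-1,2,3,6-tetrahydropyridin-2-yl}acetamide F4. Intramolecular alkylation of the nosylamide anion (Cs2CO3, MeCN, 60 °C, 2 mM, syringe-pump addition) then closes the ring and comes back to the route at 32.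

## Further compounds

F1 | step 8 | methyl (3S,7S)-3-{[(R)-tert-butylsulfinyl]amino}-7-[(tert-butyldiphenylsilyl)oxy]-9-[(4-methoxybenzyl)oxy]non-4-ynoate | COC(=O)C[C@H](N[S@](=O)C(C)(C)C)C#CC[C@H](O[Si](c1ccccc1)(c1ccccc1)C(C)(C)C)CCOCc1ccc(OC)cc1
F2 | step 8 | (3S,7S)-3-{[(R)-tert-butylsulfinyl]amino}-7-[(tert-butyldiphenylsilyl)oxy]-N-methoxy-9-[(4-methoxybenzyl)oxy]-N-methylnon-4-ynamide | CON(C)C(=O)C[C@H](N[S@](=O)C(C)(C)C)C#CC[C@H](O[Si](c1ccccc1)(c1ccccc1)C(C)(C)C)CCOCc1ccc(OC)cc1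
F3 | step 18 | 2-{(2R,6S)-1-(2-cyanoethyl)-6-[(2-pentyl-1,3-dioxolan-2-yl)methyl]-1,2,3,6-tetrahydropyridin-2-yl}-N-(4-hydroxybutyl)acetamide | CCCCCC1(C[C@H]2C=CC[C@H](CC(=O)NCCCCO)N2CCC#N)OCCO1
F4 | step 21 | N-(4-iodobutyl)-2-{(2R,6S)-1-{3-[(2-nitrophenyl)sulfonamido]propyl}-6-[(2-pentyl-1,3-dioxolan-2-yl)methyl]-1,2,3,6-tetrahydropyridin-2-yl}acetamide | CCCCCC1(C[C@H]2C=CC[C@H](CC(=O)NCCCCI)N2CCCNS(=O)(=O)c2ccccc2[N+](=O)[O-])OCCO1
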